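| flask | substrate | reagent | base | scavenger | remark | time |
|---|---|---|---|---|---|---|
| midnight | 0.50 M | 0.90 equiv | 0.30 equiv | 0.50 equiv | the very flask that is asked about, followed so far |  |
| noon | 0.50 M | 0.90 equiv | 0.30 equiv | 0.34 equiv | run made earlier |  |
| flask | 0.50 M | 0.900 equiv | 0.300 equiv | 0.500 equiv |  | 2.0 h |

| run | time / min | substrate / % | target / % |
|---|---|---|---|
| midnight | 6.00 | 23.6 | 2.1 |
| midnight | 12.0 | 8.6 | 1.3 |
| midnight | 20.0 | 4.3 | 0.7 |
| midnight | 25.0 | 3.7 | 1.9 |
| midnight | 30.0 | 2.9 | 0 |
| midnight | 40.0 | 4.5 | 0 |
| noon | 8.00 | 13.0 | 1.8 |
| noon | 15.0 | 6.0 | 1.0 |
| noon | 25.0 | 2.9 | 2.1 |
| noon | 30.0 | 3.9 | 0.6 |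
| noon | 40.0 | 1.7 | 0 |
| noon | 50.0 | 5.4 | 0.6 |

(standard deviation of a reading: 1 percentage point)
- part of the substrate that has reacted at 2.0 h
- share of the unused reagent that is free and not bound as idle adduct, at 2.0 h
- released group is meant together with its idle adduct
- on the list of suspects stand: substrate <-> dormant form; base + released group <-> salt; scavenger + released group -> scavenged by-product; substrate + reagent -> target + released group; reagent + released group <-> idle adduct; substrate + reagent + released group -> target + 2 released group
- what has gone from substrate into another species counts as reacted, even if it can come back
- the earlier runs do not show how much of reagent is bound; that part of a forecast is a guess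

1. We start with an easy balance, on the reagent, charged at 0.900 equiv against the substrate. Each target formed uses one reagent, so this charge allows target up to that figure. But the late readings of both runs average 0.737 % target, so the lost substrate has not become target.

2. Turn the scavenger: by hand, more of it takes up more released group, which should slow target formation. The late substrate readings average 3.85 % with 0.50 equiv and 3.48 % with 0.34 equiv, while one reading scatters by 1 percentage point. We see no scavenger effect.

3. Turn the time: by hand, a longer time matters if substrate is still falling. From 20.0 min to 50.0 min the substrate readings of the two runs scatter with no clear trend, around a joint mean of 3.66 %.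

4. So we balance the substrate. The parking ratio, a reading that carries the scatter of these runs, is 26.1: dormant form per free substrate once both stand still. The dormant form is the resting state, and free substrate is the charge minus target, divided by one plus the ratio.

5. For the asked flask we reckon 96.3 % reacted. The runs do not show binding, so the free share of reagent remains a guess.

6. The forecast says 96.5 % reacted and 96 % free, where our reacted figure is 96.3 %, and it reads the runs thus: “substrate is parking reversibly in the dormant form”.

7. The asked flask gives 96.3 % reacted and >99.9 % free, so both forecast values stand within tolerance.

    substrate ⇌ dormant form (K = 26.0, k = 0.00440 /s)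
    base + released group ⇌ salt, settled at all times (K = 320 /M)
    scavenger + released group → scavenged by-product (k = 0.170 /M/s)
    substrate + reagent → target + released group (k = 2.40 × 10⁻⁵ /M/s)
    reagent + released group ⇌ idle adduct, settled at all times (K = 4.00 /M)
    substrate + reagent + released group → target + 2 released group (k = 0.0370 /M²/s)

8. At 2.00 h the asked flask holds 0.519 % target, so the parking ratio gives 3.67 % free substrate, and the flask holds 3.68 %. The neighbouring flask with 3.60 equiv of reagent holds 2.13 % target, so the same reckoning gives 3.61 %, and that neighbouring flask holds 3.59 %.

(The numbers in the tables stem from a simulated flask on assumed constants.)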